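A small charge of enzyme sits between two substrates that compete for it, and I want to know how it divides.

    starting material + enzyme ⇌ complex A (K1 = 720 /M, k1 = 78000 /M/s)
    complex A → enzyme + target (k2 = 2700 /min)
    second substrate + enzyme ⇌ complex B (K3 = 980 /M, k3 = 2.6 × 10⁵ /M/s)
    complex B → enzyme + second product (k4 = 7200 /min)
    starting material → uncatalysed product (k5 = 0.026 /min)
    starting material + protic impurity → quenched substrate (k6 = 4.1 /M/min)

starting material 0.020 M; second substrate 1.00 equiv; protic impurity 2.00 mM; enzyme 0.0011 mol%

- the form that holds most of the catalyst when 30% of the starting material are converted (enzyme / complex B / complex A)
- its share of the catalyst then
- apparent order in second substrate when 30% of the starting material are converted (percent change of the rate of making target for one percent more second substrate charged)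
- apparent order in enzyme when 30% of the starting material are converted (percent change of the rate of making target for one percent more enzyme charged)
- factor on the rate of making target when 30% of the starting material are converted if second substrate is charged twice over

Complex A lasts 0.00652 s and complex B 0.00260 s, both far shorter than the 38.5 min of the uncatalysed route, so I take each as used as fast as it is made. Complex A per free enzyme is then starting material over 1.97 mM, its Michaelis constant: off rate plus forward rate, over on rate. Complex B per free enzyme is second substrate over 1.48 mM. I need these two amounts and their quotient, the hold ratio, 1.33: complex B over complex A equals the hold ratio times second substrate over starting material.

With equal charges, I can work with fractions left. At the start of this flask, starting material falls by 0.0464 /min and second substrate by 0.0433 /min, nearly one pace. So I let both stand at 70.0%. Then complex B holds 53.8% and complex A 40.5%, making complex B the resting state. Target is made in proportion to complex A, so at fixed starting material I expect a negative order in second substrate. My reckoning stops there.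

The forecast says complex B at 53%, with orders −0.61 and 1.15 and a doubling factor of 0.6: “complex B holds about 53%, complex A 41% and free enzyme 6%”. It differs from me by taking second substrate at 13.5 mM where I took 14.0 mM.

The flask gives complex B at 52.8%, orders −0.61 and 1.2, and factor 0.604, with complex A at 41.3%. After 30.0 min, this flask has 1.65% of its second substrate and 12.8% of its starting material left, so the hold ratio gives complex B over complex A as 0.171, and the states read 0.172. In the flask charged with twice the second substrate, the factor puts complex A at 25.0% at the same conversion. Through the hold ratio, that reads as 30.2 mM of second substrate left.

The numbers belong to no real substance; what happens was integrated by code.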